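Atom labels: C1 lactone carbonyl, C2 its CH2, C3 ring-fusion CH, C4 ring-fusion C(CH3), C5 oxolane CH2, C6 oxolane C(CH3)(10-phenyldecyl). Everything rests on cutting C5–C6 of the oxolane ring. The feature exploited is that quaternary C6, whose methyl and decyl arms are almost equal in size, carries the ring oxygen, so removing C5 leaves the activated C6–H of an enantiopure secondary alkyl ether. A dirhodium carbenoid at C5 inserts into this C–H with retention: one operation makes C5–C6, closes the oxolane and fixes C6. The precursor is a (3R)-5-diazo-4-oxopentanoate carrying the (S)-12-phenyldodecan-2-yl ether at C3. Methyl addition at C4 and lactonisation complete the bicycle.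

Key step: step 8

Remarks on the design
- Configuration: in the labels above the target is 3R,4R,6S. The bicycle is cis-fused. H3, the C4 methyl and the C6 methyl lie on one face of the oxolane; the lactone ring and the decyl chain lie on the other.
- C1 stays at the ester oxidation level in the insertion substrate. C6–H is then the only C–H the carbenoid can reach through a five-membered transition state.
- The hindered C3–O–C6 ether is not made by displacement at C3. A leaving group there, activated by an ester and next to the acidic C2 hydrogens, would be prone to elimination. Instead the oxygen is alkylated at a primary carbon, and C3 is then created by auxiliary-controlled C–C bond formation. This also delivers C1 and C4 as different functional groups.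
- Assumption: phenylmagnesium bromide is used as the commercial THF solution and diazomethane as a freshly prepared ethereal solution.

Step 1
Reactants: 1 phenylmagnesium bromide; 2 1,9-dibromononane (3 equiv)
Product: 3 (9-bromononyl)benzene
Conditions: Li2CuCl4 (3 mol %), THF, 0 °C; excess 2 recovered by distillation
Reagents that add atoms: none
Why: Copper-catalysed Grignard–alkyl halide cross-coupling (Kochi type) substitutes one primary C–Br bond, and the threefold excess of 2 keeps double arylation statistically minor while the well-separated boiling points allow 3 to be purified and 2 to be recycled.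

Step 2
Reactants: 3 (9-bromononyl)benzene; 4 (S)-propylene oxide
Product: 6 (2S)-12-phenyldodecan-2-ol, via 9-phenylnonylmagnesium bromide 5 (not isolated)
Conditions: Mg, THF, reflux; then CuI (10 mol %), 4, THF, −30 → 0 °C
Reagents that add atoms: magnesium, [Mg] (retained only in 5)
Why: Copper-catalysed SN2 opening of a terminal epoxide by a Grignard reagent takes place at the unsubstituted CH2, so the C–O stereocentre of 4 is not touched and is carried over as (S)-configured C6.

Step 3
Reactants: 6 (2S)-12-phenyldodecan-2-ol; 7 bromoacetic acid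
Product: 8 {[(2S)-12-phenyldodecan-2-yl]oxy}acetic acid
Conditions: NaH (3 equiv), THF, 0 °C → reflux; then 1 M HCl
Reagents that add atoms: none
Why: Williamson ether synthesis of the sodium alkoxide of 6 on sodium bromoacetate forms the C–O bond at a primary carbon that cannot eliminate, and since the C6–O bond is never broken the carbinol configuration is retained.

Step 4
Reactants: 8 {[(2S)-12-phenyldodecan-2-yl]oxy}acetic acid; 9 (4S)-4-benzyl-1,3-oxazolidin-2-one
Product: 11 (4S)-4-benzyl-3-({[(2S)-12-phenyldodecan-2-yl]oxy}acetyl)-1,3-oxazolidin-2-one, via pivalic mixed anhydride 10 (not isolated)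
Conditions: PivCl, Et3N, THF, −20 °C; then LiCl, 9, −20 °C → rt
Reagents that add atoms: pivaloyl chloride, CC(C)(C)C(=O)Cl (retained only in 10)
Why: N-acylation of an Evans oxazolidinone through a mixed pivalic anhydride, in which the tert-butyl group steers the LiCl-activated auxiliary to the glycolyl carbonyl; no stereocentre is involved.

Step 5
Reactants: 11 (4S)-4-benzyl-3-({[(2S)-12-phenyldodecan-2-yl]oxy}acetyl)-1,3-oxazolidin-2-one; 12 methyl bromoacetate (3 equiv)
Product: 14 methyl (3R)-4-[(4S)-4-benzyl-2-oxo-1,3-oxazolidin-3-yl]-4-oxo-3-{[(2S)-12-phenyldodecan-2-yl]oxy}butanoate, via sodium Z-enolate 13 (not isolated)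
Conditions: NaN(SiMe3)2 (1.1 equiv), THF, −78 °C; then 12, −78 → −45 °C
Reagents that add atoms: sodium hexamethyldisilazide, [Na+].C[Si](C)(C)[N-][Si](C)(C)C (sodium retained only in 13)
Why: Evans asymmetric alkylation of a glycolate imide: the sodium-chelated Z-enolate is shielded on one face by the benzyl group of the (4S)-auxiliary, so the highly SN2-reactive α-bromo ester enters from the other face and sets C3 as R, while C4 (imide) and C1 (methyl ester) emerge already differentiated.

Step 6
Reactants: 14 methyl (3R)-4-[(4S)-4-benzyl-2-oxo-1,3-oxazolidin-3-yl]-4-oxo-3-{[(2S)-12-phenyldodecan-2-yl]oxy}butanoate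
Product: 16 (2R)-4-methoxy-4-oxo-2-{[(2S)-12-phenyldodecan-2-yl]oxy}butanoic acid, via peroxy acid 15 (not isolated)
Conditions: LiOH, H2O2, aq. THF, 0 °C; Na2SO3; then 1 M HCl to pH 3
Reagents that add atoms: hydrogen peroxide, OO
Why: Hydroperoxide cleavage of an N-acyl oxazolidinone: the α-effect nucleophile LiOOH attacks the exocyclic imide carbonyl far faster than the methyl ester is saponified at 0 °C, sulfite reduces the peroxy acid, and the weakly basic medium should neither epimerise C3 nor eliminate the β-alkoxy group.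

Step 7
Reactants: 16 (2R)-4-methoxy-4-oxo-2-{[(2S)-12-phenyldodecan-2-yl]oxy}butanoic acid
Product: 18 methyl (3R)-5-diazo-4-oxo-3-{[(2S)-12-phenyldodecan-2-yl]oxy}pentanoate, via isobutyl carbonic anhydride 17 (not isolated)
Conditions: i-BuOCOCl, N-methylmorpholine, THF, −20 °C; then CH2N2 (excess), Et2O, −20 → 0 °C
Reagents that add atoms: diazomethane, C=[N+]=[N-]; isobutyl chloroformate, CC(C)COC(=O)Cl (retained only in 17)
Why: Acylation of diazomethane (first stage of an Arndt–Eistert sequence) through a mixed carbonic anhydride made at −20 °C avoids HCl, ketene formation and the acyl interchange known for succinic half-ester chlorides, so C3 and the C1/C4 assignment are preserved.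

Step 8
Reactants: 18 methyl (3R)-5-diazo-4-oxo-3-{[(2S)-12-phenyldodecan-2-yl]oxy}pentanoate
Product: 19 methyl 2-[(2R,5S)-5-methyl-3-oxo-5-(10-phenyldecyl)oxolan-2-yl]acetate
Conditions: Rh2(OAc)4 (1 mol %), dry CH2Cl2, rt, 18 added by syringe pump (final ca. 0.01 M)
Reagents that add atoms: none
Why: Rh2(OAc)4 expels N2 from 18 and the electrophilic carbenoid at C5 inserts into the C6–H bond through a concerted but asynchronous three-centre transition state in which hydride character develops at H and positive charge at C6. The closest known reaction type is the dirhodium-catalysed intramolecular 1,5 C–H insertion of α-alkoxy-α'-diazoketones next to the ether oxygen, an established entry to oxolan-3-ones. The oxolane ring (O, C3, C4, C5, C6) closes by C5–C6 bond formation through a five-membered cyclic array, the preferred ring size for such insertions. The new quaternary stereocentre C6 is controlled solely by the configuration of the secondary ether carbon bought with 4, because C5 takes the place of H from the same side (retention, S), so methyl and decyl never have to be told apart. The step needs site selectivity, and the substrate secures it: C6–H is the only C–H within five-ring reach, it is tertiary and lone-pair activated, C1 carries no hydrogen, and the C6 methyl and C7 hydrogens would demand a six-membered transition state. Neutral conditions leave the enolisable C3 centre intact, slow addition at high dilution suppresses carbene dimers, and reversible capture by the ester carbonyl oxygen finds no trap and should drain back to insertion.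

Step 9
Reactants: 19 methyl 2-[(2R,5S)-5-methyl-3-oxo-5-(10-phenyldecyl)oxolan-2-yl]acetate
Product: 21 plakortolide ether (3aR,5S,6aR)-5,6a-dimethyl-5-(10-phenyldecyl)tetrahydrofuro[3,2-b]furan-2(3H)-one, via hydroxy ester 20 (not isolated)
Conditions: MeMgBr (1.3 equiv), anhydrous CeCl3 (1.5 equiv), THF, −78 °C; aqueous quench at −78 °C; then CSA (10 mol %), CH2Cl2, rt
Reagents that add atoms: methylmagnesium bromide, C[Mg]Br
Why: Imamoto-type organocerium 1,2-addition followed by acid-catalysed lactonisation: the weakly basic reagent should take the ketone ahead of the ester without enolising C3 or opening the ring by retro-oxa-Michael, it approaches the face carrying only H3 and the C6 methyl (anti to the C3 acetate arm and the C6 decyl chain) and so sets C4 as R with OH cis to the arm, and only this cis isomer can close the γ-lactone.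

Compound list
1 | phenylmagnesium bromide | Br[Mg]c1ccccc1 | starting material
2 | 1,9-dibromononane | BrCCCCCCCCCBr | starting material
3 | (9-bromononyl)benzene | BrCCCCCCCCCc1ccccc1 | intermediate
4 | (S)-propylene oxide, (2S)-2-methyloxirane | C[C@H]1CO1 | starting material
5 | 9-phenylnonylmagnesium bromide | Br[Mg]CCCCCCCCCc1ccccc1 | intermediate
6 | (2S)-12-phenyldodecan-2-ol | O[C@@H](C)CCCCCCCCCCc1ccccc1 | intermediate
7 | bromoacetic acid | OC(=O)CBr | starting material
8 | {[(2S)-12-phenyldodecan-2-yl]oxy}acetic acid | OC(=O)CO[C@@H](C)CCCCCCCCCCc1ccccc1 | intermediate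
9 | (4S)-4-benzyl-1,3-oxazolidin-2-one | O=C1N[C@@H](Cc2ccccc2)CO1 | starting material
10 | {[(2S)-12-phenyldodecan-2-yl]oxy}acetic pivalic anhydride | CC(C)(C)C(=O)OC(=O)CO[C@@H](C)CCCCCCCCCCc1ccccc1 | intermediate
11 | (4S)-4-benzyl-3-({[(2S)-12-phenyldodecan-2-yl]oxy}acetyl)-1,3-oxazolidin-2-one | O=C(CO[C@@H](C)CCCCCCCCCCc1ccccc1)N2C(=O)OC[C@@H]2Cc3ccccc3 | intermediate
12 | methyl bromoacetate | COC(=O)CBr | starting material
13 | sodium (Z)-enolate of 11 | [Na+].[O-]/C(=C\O[C@@H](C)CCCCCCCCCCc1ccccc1)N2C(=O)OC[C@@H]2Cc3ccccc3 | intermediate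
14 | methyl (3R)-4-[(4S)-4-benzyl-2-oxo-1,3-oxazolidin-3-yl]-4-oxo-3-{[(2S)-12-phenyldodecan-2-yl]oxy}butanoate | COC(=O)C[C@@H](O[C@@H](C)CCCCCCCCCCc1ccccc1)C(=O)N2C(=O)OC[C@@H]2Cc3ccccc3 | intermediate
15 | (2R)-4-methoxy-4-oxo-2-{[(2S)-12-phenyldodecan-2-yl]oxy}butaneperoxoic acid | COC(=O)C[C@@H](O[C@@H](C)CCCCCCCCCCc1ccccc1)C(=O)OO | intermediate
16 | (2R)-4-methoxy-4-oxo-2-{[(2S)-12-phenyldodecan-2-yl]oxy}butanoic acid | COC(=O)C[C@@H](O[C@@H](C)CCCCCCCCCCc1ccccc1)C(=O)O | intermediate
17 | isobutyl carbonic anhydride of 16 | COC(=O)C[C@@H](O[C@@H](C)CCCCCCCCCCc1ccccc1)C(=O)OC(=O)OCC(C)C | intermediate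
18 | methyl (3R)-5-diazo-4-oxo-3-{[(2S)-12-phenyldodecan-2-yl]oxy}pentanoate | COC(=O)C[C@@H](O[C@@H](C)CCCCCCCCCCc1ccccc1)C(=O)C=[N+]=[N-] | intermediate
19 | methyl 2-[(2R,5S)-5-methyl-3-oxo-5-(10-phenyldecyl)oxolan-2-yl]acetate | C[C@]1(CCCCCCCCCCc2ccccc2)CC(=O)[C@@H](CC(=O)OC)O1 | intermediate
20 | methyl 2-[(2R,3R,5S)-3-hydroxy-3,5-dimethyl-5-(10-phenyldecyl)oxolan-2-yl]acetate | C[C@]1(CCCCCCCCCCc2ccccc2)C[C@@](C)(O)[C@@H](CC(=O)OC)O1 | intermediate
21 | plakortolide ether, (3aR,5S,6aR)-5,6a-dimethyl-5-(10-phenyldecyl)tetrahydrofuro[3,2-b]furan-2(3H)-one | C[C@]1(CCCCCCCCCCc2ccccc2)C[C@@]2(C)OC(=O)C[C@H]2O1 | target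

Total step count: 9. Longest linear sequence: 9.

Steps most likely to fail

Step 8.
- Risk: the carbenoid may be diverted before it reaches C6–H. It could be captured by the C1 ester carbonyl oxygen. Stepwise hydride abstraction could be followed by O-closure or by loss of stereochemical memory at C6. Carbene dimerisation is also possible.
- Fallback: it sets out from 18 and returns at 21, replacing the metal carbenoid by a free alkylidene carbene and changing the endgame. Aqueous HI in CHCl3 at 0 °C reduces the diazoketone to methyl (3R)-4-oxo-3-{[(2S)-12-phenyldodecan-2-yl]oxy}pentanoate F1. Its methyl group becomes the C4 methyl of the target. Lithiated trimethylsilyldiazomethane (THF, −78 → 0 °C, Colvin-type olefination with loss of N2) gives an alkylidene carbene whose carbene carbon is the new C5. The well-known 1,5 C–H insertion of such carbenes next to ether oxygen, again with retention, should give methyl 2-[(2R,5S)-3,5-dimethyl-5-(10-phenyldecyl)-2,5-dihydrofuran-2-yl]acetate F2. LiOH in aqueous THF gives 2-[(2R,5S)-3,5-dimethyl-5-(10-phenyldecyl)-2,5-dihydrofuran-2-yl]acetic acid F3. Iodolactonisation (I2, NaHCO3, MeCN) closes the γ-lactone at the tertiary C4, with the cis fusion dictated by the tether, and gives (3aR,5S,6S,6aS)-6-iodo-5,6a-dimethyl-5-(10-phenyldecyl)tetrahydrofuro[3,2-b]furan-2(3H)-one F4. Bu3SnH/AIBN removes the iodine to reach 21.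

Step 5.
- Risk: the thermally fragile glycolate enolate may decay before it is alkylated. It may be acylated at the ester carbonyl of 12. Base may also eliminate the β-alkoxy group from the product.
- Fallback: it sets out from 11 and returns at 14, bringing in C2–C1 as a masked alkene. The same enolate is alkylated with allyl iodide, the best-behaved electrophile for glycolate imides and one that cannot acylate, to give (4S)-4-benzyl-3-[(2R)-2-{[(2S)-12-phenyldodecan-2-yl]oxy}pent-4-enoyl]-1,3-oxazolidin-2-one F5. Ozonolysis (O3, CH2Cl2, −78 °C; Me2S) gives (3R)-4-[(4S)-4-benzyl-2-oxo-1,3-oxazolidin-3-yl]-4-oxo-3-{[(2S)-12-phenyldodecan-2-yl]oxy}butanal F6. Pinnick oxidation (NaClO2, NaH2PO4, 2-methyl-2-butene) gives (3R)-4-[(4S)-4-benzyl-2-oxo-1,3-oxazolidin-3-yl]-4-oxo-3-{[(2S)-12-phenyldodecan-2-yl]oxy}butanoic acid F7. Esterification with trimethylsilyldiazomethane in MeOH/toluene leads to 14.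

Step 9.
- Risk: facial selectivity at C4 may be poor. The nucleophile may over-add to the ester or to the newly formed lactone. Base may open the ring by retro-oxa-Michael, with loss of C3.
- Fallback: it sets out from 19 and returns at 21. C4 is set by a tethered ring closure, so the face of attack on the ketone no longer matters. Non-basic Lombardo methylenation (Zn, CH2Br2, TiCl4, THF/CH2Cl2), which spares esters, gives methyl 2-[(2R,5S)-5-methyl-3-methylidene-5-(10-phenyldecyl)oxolan-2-yl]acetate F8. LiOH gives 2-[(2R,5S)-5-methyl-3-methylidene-5-(10-phenyldecyl)oxolan-2-yl]acetic acid F9. The 5-exo iodolactonisation (I2, NaHCO3, MeCN) can only deliver the carboxylate to C4 from the face of the C3 arm, giving (3aR,5S,6aR)-6a-(iodomethyl)-5-methyl-5-(10-phenyldecyl)tetrahydrofuro[3,2-b]furan-2(3H)-one F10. Bu3SnH/AIBN converts CH2I into the C4 methyl group of 21.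

Further compounds
F1 | step 8 | methyl (3R)-4-oxo-3-{[(2S)-12-phenyldodecan-2-yl]oxy}pentanoate | COC(=O)C[C@@H](O[C@@H](C)CCCCCCCCCCc1ccccc1)C(C)=O
F2 | step 8 | methyl 2-[(2R,5S)-3,5-dimethyl-5-(10-phenyldecyl)-2,5-dihydrofuran-2-yl]acetate | C[C@]1(CCCCCCCCCCc2ccccc2)C=C(C)[C@@H](CC(=O)OC)O1
F3 | step 8 | 2-[(2R,5S)-3,5-dimethyl-5-(10-phenyldecyl)-2,5-dihydrofuran-2-yl]acetic acid | C[C@]1(CCCCCCCCCCc2ccccc2)C=C(C)[C@@H](CC(=O)O)O1
F4 | step 8 | (3aR,5S,6S,6aS)-6-iodo-5,6a-dimethyl-5-(10-phenyldecyl)tetrahydrofuro[3,2-b]furan-2(3H)-one | C[C@]1(CCCCCCCCCCc2ccccc2)[C@H](I)[C@@]2(C)OC(=O)C[C@H]2O1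
F5 | step 5 | (4S)-4-benzyl-3-[(2R)-2-{[(2S)-12-phenyldodecan-2-yl]oxy}pent-4-enoyl]-1,3-oxazolidin-2-one | C=CC[C@@H](O[C@@H](C)CCCCCCCCCCc1ccccc1)C(=O)N2C(=O)OC[C@@H]2Cc3ccccc3
F6 | step 5 | (3R)-4-[(4S)-4-benzyl-2-oxo-1,3-oxazolidin-3-yl]-4-oxo-3-{[(2S)-12-phenyldodecan-2-yl]oxy}butanal | O=CC[C@@H](O[C@@H](C)CCCCCCCCCCc1ccccc1)C(=O)N2C(=O)OC[C@@H]2Cc3ccccc3
F7 | step 5 | (3R)-4-[(4S)-4-benzyl-2-oxo-1,3-oxazolidin-3-yl]-4-oxo-3-{[(2S)-12-phenyldodecan-2-yl]oxy}butanoic acid | OC(=O)C[C@@H](O[C@@H](C)CCCCCCCCCCc1ccccc1)C(=O)N2C(=O)OC[C@@H]2Cc3ccccc3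
F8 | step 9 | methyl 2-[(2R,5S)-5-methyl-3-methylidene-5-(10-phenyldecyl)oxolan-2-yl]acetate | C[C@]1(CCCCCCCCCCc2ccccc2)CC(=C)[C@@H](CC(=O)OC)O1
F9 | step 9 | 2-[(2R,5S)-5-methyl-3-methylidene-5-(10-phenyldecyl)oxolan-2-yl]acetic acid | C[C@]1(CCCCCCCCCCc2ccccc2)CC(=C)[C@@H](CC(=O)O)O1
F10 | step 9 | (3aR,5S,6aR)-6a-(iodomethyl)-5-methyl-5-(10-phenyldecyl)tetrahydrofuro[3,2-b]furan-2(3H)-one | C[C@]1(CCCCCCCCCCc2ccccc2)C[C@@]2(CI)OC(=O)C[C@H]2O1
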